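Remarks on the chemistry (assumptions):
- The SMILES is taken literally: ring A (prenyl ring) is 2,6-cis (2S,6R) and ring B (hydroxyprenyl ring) is 2,6-trans (2'R,6'S), on an all-E nonaene.
- Compounds 1, 3, 8, 12, 18 and 31 are taken to be catalogue compounds.
- Carotenoid numbering is used: ring carbons C-1 (CMe2) to C-6, chain C-7 to C-15, primes for ring B, and C-1'' to C-4'' for the C5 side chain on C-2 or C-2'.

## Structural features

1. The target is a C50 carotenoid: two ε-type end rings (1,1,5-trimethylcyclohex-4-enes) are joined through C-6 and C-6' by an all-E nonaene (C-7 to C-7') with methyl groups at C-9, C-13, C-13' and C-9'.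
2. Each ring has two stereocentres, C-2 and C-6, which are not adjacent but flank the quaternary C-1.
3. Ring A carries a 3-methylbut-2-enyl group at C-2 and is 2,6-cis (2S,6R); ring B carries an (E)-4-hydroxy-3-methylbut-2-enyl group at C-2' and is 2,6-trans (2'R,6'S).
4. In space C-2 and C-2' have the same configuration and C-6 and C-6' the opposite one, so the two halves differ in side chain, in relative configuration and in one hydroxyl, and no two-directional end-group synthesis can serve.
5. Fragile elements are the nonaene (light, oxygen, acid), the doubly allylic C-6–H and C-6'–H, the skipped C-4=C-5 ring alkenes (acid or base moves them into conjugation or to the exocyclic position), the prenyl-type alkenes (cation–olefin chemistry) and the primary allylic alcohol.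
6. The real difficulty is to set C-6 next to the quaternary carbon in either sense relative to C-2, at will, while fixing the ring alkene at C-4=C-5.
7. The feature exploited is that C-4, C-5 and C-6 form an allyl unit ending at C-6, and that C-2 is β to C-4. An oxygen on C-4 can therefore, as a carbonyl, direct conjugate addition to C-2, and then, as a carbinol ether, hand its configuration suprafacially to C-6 in a [2,3] shift that also places the double bond at C-4=C-5.

## Logic of the disconnections

In one sentence: both ε-rings arise by [2,3]-Wittig rearrangement of the C-4 but-2-ynyl ethers 13 and 24, which share the C-2 configuration and are epimeric at the carbinol carbon.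

- **36 ⇒ 35 ⇒ 30 + 33.** The O–Si bond is tactical. The strategic cut is C-11'=C-12'. It divides the C50 polyene into a ring-B C20 phosphonium salt and a C30 aldehyde. The forward Wittig step must tolerate the C-6 and C-6' methine hydrogens and be followed by Z to E equilibration.
- **33 ⇒ 20 + 31.** The cut is C-11=C-12. The central C10 unit is a catalogue dialdehyde, and because the two ends differ the olefinations must be sequential. The demand is mono-olefination of 31.
- **20 ⇒ 19 ⇒ 17 and 30 ⇒ 29 ⇒ 28.** The cuts are C-11–P and C-9–C-10. Each end group is reduced to an ionone-type methyl ketone. The forward steps need 1,2-addition of a vinyl nucleophile and ionisation of a tertiary allylic carbinol without disturbing the ε-alkene.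
- **17 ⇒ 15 ⇒ 13 and 28 ⇒ 26 ⇒ 24 (key).** The cut is C-6–C-7, with the alkene returned from C-4=C-5 to C-5=C-6 and oxygen placed on C-4. This removes the hindered C-6 stereocentre and replaces it by a carbinol centre; the cis ring comes from 13 and the trans ring from 24. The demand is a concerted suprafacial shift after site-selective lithiation.
- **13 ⇒ 11 + 12 ⇒ 10 and 24 ⇒ 23 + 12 ⇒ 22.** The cuts are O–C-7 and C-4–H. Both carbinol epimers come from enones of one C-2 series. The reduction must be reagent-controlled in both senses.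
- **22 ⇒ 21 ⇒ 10.** The cuts are O–Si and the C-4''–O bond (a C–H oxidation). Both ring series then descend from the single enone 10. The oxidation must be selective for the E-methyl group of the prenyl unit.
- **10 ⇒ 7 + 8, 7 ⇒ 6 ⇒ 4.** The cut is C-2''=C-3'', then the oxidation level at C-2''. The side chain is reduced to a vinyl group. The forward steps need chemoselectivity against the ring enone.
- **4 ⇒ 2 + 3, 2 ⇒ 1.** The cut is C-2–C-1''. This is the only stereocentre set by a catalyst; all others are relayed from it or from the C-4 carbinol. The addition must choose the unsubstituted enone arm of 2 and one enone face.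

## Other disconnections considered

Alternative 1: the route most chemists would draw first.
- Cut: C-11=C-12 and C-11'=C-12' (C20 + C10 + C20 Wittig with 31), and, within each end group, C-1–C-6 by a biomimetic cation–olefin cyclisation.
- Forward key step: acid-mediated cyclisation of the acyclic trienone A1, whose C-2 stereocentre is set beforehand; the isopropenyl group is protonated and the tertiary cation closes onto the C-5=C-6 alkene.
- Grounds against: a chair transition state places both the C-2 side chain and the C-6 enone arm equatorial, so it can only give the cis ketone 17; the trans ketone 28 is out of reach.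
- The prenyl alkene on C-2 is protonated as easily as the isopropenyl group and would start competing cyclisations.
- Loss of the proton from the C-5 cation gives α, β and γ double-bond isomers.
- The chosen plan never passes through a cation and reaches both relative configurations from one enone.

Alternative 2: iterative conjugate addition.
- Cut: C-6–C-7 by a second 1,4-addition.
- Forward key step: addition of a vinyl cuprate to the remaining enone of 10 (or 22) anti to the C-2 chain, trapping of the enolate as the enol triflate A2, then reduction of the triflate to the C-4=C-5 alkene.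
- Grounds against: the acceptor carbon is flanked by the quaternary C-1 and carries an α-methyl group, so an intermolecular cuprate addition is expected to be slow.
- Facial control by the C-2 chain can only give the trans ring; the cis ring A would need a separate solution.
- The [2,3] shift is intramolecular, so hindrance matters less, and it gives either diastereomer by choice of the carbinol epimer.

Alternative 3: C–C cleavage of a terpene.
- Cut: the cyclobutane bond between the carbonyl-bearing bridgehead and the CH2 bridge of verbenone A3. Its CMe2 carbon, two bridgeheads and methyl-bearing alkene map onto C-1, C-2, C-6 and C-5=C-4.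
- Forward key step: reductive opening of the α-keto cyclobutane and prenylation of the resulting enolate to give A4.
- Grounds against: β-scission of the ketyl should break the other cyclobutane bond, to the gem-dimethyl carbon, because that gives a tertiary radical; the product would be a p-menthane.
- C-7 would arrive as an unfunctionalised methyl group.
- A carbonyl would remain at C-3 and would have to be deleted without moving the C-4=C-5 alkene.
- Only one relative configuration would be available.

Key step: step 8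

## Steps

**Common part (steps 1 to 5)**

Step 1
Reactants: 1 2,4,4-trimethylcyclohex-2-en-1-one
Product: 2 2,4,4-trimethylcyclohexa-2,5-dien-1-one
Conditions: DDQ (1.2 equiv), TsOH (cat.), 1,4-dioxane, reflux
Reagents that add atoms: none
Why: Dehydrogenation of an enone by DDQ (hydride abstraction from C-5 of the acid-formed dienol); C-4 is quaternary, so only the cross-conjugated dienone can form and it cannot aromatise.

Step 2
Reactants: 2 2,4,4-trimethylcyclohexa-2,5-dien-1-one; 3 potassium trifluoro(vinyl)borate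
Product: 4 (5R)-5-ethenyl-2,4,4-trimethylcyclohex-2-en-1-one
Conditions: [Rh(cod)2]PF6 (3 mol %), (R)-BINAP (3.3 mol %), 3 (2 equiv), toluene/H2O 4:1, 105 °C
Reagents that add atoms: potassium trifluoro(vinyl)borate (3), C=C[B-](F)(F)F.[K+]
Why: Rhodium-catalysed asymmetric 1,4-addition of an alkenylboron reagent (Hayashi–Miyaura reaction); the vinyl–rhodium species inserts only the α-unsubstituted C5=C6 arm because the α-methyl arm is a far poorer acceptor, and the (R)-BINAP complex selects the enone face (the mirror image of the sense in which (S)-BINAP gives (S)-3-phenylcyclohexanone), which sets C-5 (carotenoid C-2) as R; water protonates the oxa-π-allyl rhodium.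

Step 3
Reactants: 4 (5R)-5-ethenyl-2,4,4-trimethylcyclohex-2-en-1-one
Product: 6 (5S)-5-(2-hydroxyethyl)-2,4,4-trimethylcyclohex-2-en-1-one, via pinacol boronate 5 (not isolated)
Conditions: pinacolborane (1.3 equiv), RhCl(PPh3)3 (2 mol %), THF, 25 °C; then NaBO3·4H2O, THF/H2O, 25 °C
Reagents that add atoms: pinacolborane, [H]B1OC(C)(C)C(C)(C)O1; sodium perborate, [Na+].[O-]OB=O
Why: Rhodium-catalysed anti-Markovnikov hydroboration of a terminal alkene is chemoselective over ketones and should leave the hindered s-trans enone alone; perborate oxidises the C–B bond under conditions too mild for nucleophilic epoxidation of the enone; the stereocentre is untouched (the descriptor becomes S only through a priority change).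

Step 4
Reactants: 6 (5S)-5-(2-hydroxyethyl)-2,4,4-trimethylcyclohex-2-en-1-one
Product: 7 2-[(1S)-2,2,4-trimethyl-5-oxocyclohex-3-en-1-yl]acetaldehyde
Conditions: TEMPO (0.1 equiv), PhI(OAc)2 (1.1 equiv), CH2Cl2, 25 °C
Reagents that add atoms: none
Why: TEMPO/PhI(OAc)2 oxidation of a primary alcohol stops at the aldehyde and does not touch the enone; the stereocentre is β to the new carbonyl and cannot epimerise.

Step 5
Reactants: 7 2-[(1S)-2,2,4-trimethyl-5-oxocyclohex-3-en-1-yl]acetaldehyde; 8 isopropyltriphenylphosphonium iodide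
Product: 10 (5S)-2,4,4-trimethyl-5-(3-methylbut-2-en-1-yl)cyclohex-2-en-1-one, via isopropylidene ylide 9 (not isolated)
Conditions: 8 (1.1 equiv), n-BuLi (1.05 equiv), THF, 0 °C; then 7, −78 → 0 °C
Reagents that add atoms: isopropyltriphenylphosphonium iodide (8), CC(C)[P+](c1ccccc1)(c1ccccc1)c1ccccc1.[I-]
Why: Wittig olefination with a non-stabilised ylide; at −78 °C the ylide should react with the aldehyde far faster than with the conjugated, α-branched ring ketone; an isopropylidene group raises no geometry issue.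

**Ring A series (steps 6 to 11)**

Step 6
Reactants: 10 (5S)-2,4,4-trimethyl-5-(3-methylbut-2-en-1-yl)cyclohex-2-en-1-one
Product: 11 (1R,5S)-2,4,4-trimethyl-5-(3-methylbut-2-en-1-yl)cyclohex-2-en-1-ol
Conditions: (S)-Me-CBS oxazaborolidine (0.2 equiv), catecholborane (1.8 equiv), toluene, −78 °C; aq. NaOH work-up
Reagents that add atoms: none
Why: Corey–Bakshi–Shibata reduction with the C-2 methyl alkene arm as the large group (the (S)-catalyst in the sense that gives (R)-1-phenylethanol from acetophenone) should give the 1R carbinol, cis to the C-5 side chain; the substrate's own preference (pseudo-axial hydride delivery, as in carvone to cis-carveol) is expected to point the same way; catecholborane at −78 °C does not hydroborate the prenyl group.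

Step 7
Reactants: 11 (1R,5S)-2,4,4-trimethyl-5-(3-methylbut-2-en-1-yl)cyclohex-2-en-1-ol; 12 1-bromobut-2-yne
Product: 13 (4S,6R)-6-(but-2-yn-1-yloxy)-1,3,3-trimethyl-4-(3-methylbut-2-en-1-yl)cyclohex-1-ene
Conditions: NaH (1.3 equiv), 12 (1.5 equiv), Bu4NI (cat.), THF/DMF, 0 → 25 °C
Reagents that add atoms: 1-bromobut-2-yne (12), CC#CCBr
Why: Williamson etherification of the sodium alkoxide with a reactive propargylic bromide; no stereocentre is affected.

Step 8
Reactants: 13 (4S,6R)-6-(but-2-yn-1-yloxy)-1,3,3-trimethyl-4-(3-methylbut-2-en-1-yl)cyclohex-1-ene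
Product: 15 1-[(1R,5S)-2,6,6-trimethyl-5-(3-methylbut-2-en-1-yl)cyclohex-2-en-1-yl]but-2-yn-1-ol (mixture of carbinol epimers), via α-lithio ether 14 (not isolated)
Conditions: n-BuLi (1.5 equiv), THF, −78 → −30 °C; then H2O
Reagents that add atoms: none
Why: n-BuLi removes a proton from the O–CH2 group, which is both propargylic and α to oxygen, to give 14; this carbanion attacks C-6 (cyclohexene C-2) through a five-membered envelope transition state while the C-4–O bond breaks and the alkene moves to C-4=C-5, a concerted suprafacial [2,3]-sigmatropic shift. The closest known reaction type is the [2,3]-Wittig rearrangement of allyl propargyl ethers, which is established for cyclic allylic ethers. No ring is closed; the six-membered ring is already present. The new C-6 stereocentre is controlled by the C-4 carbinol configuration through 1,3-chirality transfer: C-7 is delivered to the face that carried oxygen, which in 13 is the face of the C-2 side chain, so the ring becomes 2,6-cis (6R). The carbinol centre at C-7 forms without needed control and is erased in step 9. The step needs lithiation at O–CH2 and not at the terminal methyl or at C-4–H, which the combined propargylic and α-oxygen activation should secure, and it needs the [2,3] path over the [1,2] radical-pair path, which low temperature and the short intramolecular reach to C-6 should secure despite the neighbouring quaternary carbon. The reacting conformer must hold the C–O bond pseudo-axial, which in the cis series also puts the C-2 chain axial; this costs energy but is accessible because an axial chain next to the gem-dimethyl carbon loses one gauche interaction. The ring alkene reaches the ε-position without any cationic or conjugated intermediate, so no double-bond isomers can arise.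

Step 9
Reactants: 15 1-[(1R,5S)-2,6,6-trimethyl-5-(3-methylbut-2-en-1-yl)cyclohex-2-en-1-yl]but-2-yn-1-ol
Product: 17 (3E)-4-[(1R,5S)-2,6,6-trimethyl-5-(3-methylbut-2-en-1-yl)cyclohex-2-en-1-yl]but-3-en-2-one, via allenol 16 (not isolated)
Conditions: ReOCl3(OPPh3)(SMe2) (5 mol %), DME, 25 °C
Reagents that add atoms: none
Why: Meyer–Schuster rearrangement: oxo-rhenium-catalysed 1,3-transposition of the propargylic hydroxyl gives allenol 16, which tautomerises to the conjugated ketone, and thermodynamic control should give the E-enone; the catalyst acts on the hydroxyl and not on the alkyne π-bond, so the 1,5-enyne should not cycloisomerise; both carbinol epimers converge and C-6 is untouched.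

Step 10
Reactants: 17 (3E)-4-[(1R,5S)-2,6,6-trimethyl-5-(3-methylbut-2-en-1-yl)cyclohex-2-en-1-yl]but-3-en-2-one; 18 vinylmagnesium bromide
Product: 19 (1E)-3-methyl-1-[(1R,5S)-2,6,6-trimethyl-5-(3-methylbut-2-en-1-yl)cyclohex-2-en-1-yl]penta-1,4-dien-3-ol (mixture of carbinol epimers)
Conditions: 18 (1.5 equiv), THF, −20 → 0 °C; aq. NH4Cl
Reagents that add atoms: vinylmagnesium bromide (18), C=C[Mg]Br
Why: 1,2-addition of a vinyl Grignard reagent to an α-ionone-type enone, the standard entry to vinyl-ionols; the new C-9 carbinol centre forms without control and is erased in step 11.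

Step 11
Reactants: 19 (1E)-3-methyl-1-[(1R,5S)-2,6,6-trimethyl-5-(3-methylbut-2-en-1-yl)cyclohex-2-en-1-yl]penta-1,4-dien-3-ol
Product: 20 [(2E,4E)-3-methyl-5-[(1R,5S)-2,6,6-trimethyl-5-(3-methylbut-2-en-1-yl)cyclohex-2-en-1-yl]penta-2,4-dien-1-yl]triphenylphosphonium bromide
Conditions: PPh3·HBr (1.05 equiv), CH2Cl2, 0 → 25 °C; trituration to remove the 9Z salt
Reagents that add atoms: triphenylphosphine hydrobromide, [Br-].c1ccc(cc1)[PH+](c1ccccc1)c1ccccc1
Why: Allylic phosphonium salt formation: Ph3PH+ ionises the tertiary, doubly allylic carbinol and PPh3 captures the pentadienyl cation at its unhindered primary terminus C-11, as in the usual C15 Wittig salts; this weak acid should not protonate the ring or prenyl alkenes, and C-6 is untouched.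

**Ring B series (steps 12 to 19)**

Step 12
Reactants: 10 (5S)-2,4,4-trimethyl-5-(3-methylbut-2-en-1-yl)cyclohex-2-en-1-one
Product: 21 (5S)-5-[(2E)-4-hydroxy-3-methylbut-2-en-1-yl]-2,4,4-trimethylcyclohex-2-en-1-one
Conditions: SeO2 (0.5 equiv), t-BuOOH (3 equiv), salicylic acid (0.1 equiv), CH2Cl2, 0 → 25 °C
Reagents that add atoms: tert-butyl hydroperoxide, CC(C)(C)OO; selenium dioxide, O=[Se]=O
Why: SeO2 allylic oxidation (ene reaction, then [2,3] shift of the allylseleninic acid) of a gem-dimethyl alkene occurs at the methyl group E to the chain and gives the E-allylic alcohol; the only other alkene is the electron-poor enone, which should not undergo the ene step.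

Step 13
Reactants: 21 (5S)-5-[(2E)-4-hydroxy-3-methylbut-2-en-1-yl]-2,4,4-trimethylcyclohex-2-en-1-one
Product: 22 (5S)-5-{(2E)-4-[(tert-butyldiphenylsilyl)oxy]-3-methylbut-2-en-1-yl}-2,4,4-trimethylcyclohex-2-en-1-one
Conditions: TBDPSCl (1.2 equiv), imidazole (2.5 equiv), DMF, 25 °C
Reagents that add atoms: tert-butyl(chloro)diphenylsilane, CC(C)(C)[Si](Cl)(c1ccccc1)c1ccccc1
Why: Silylation of a primary alcohol; the TBDPS ether is chosen because it should survive n-BuLi, the Grignard reagent and the weakly acidic phosphonium-forming step.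

Step 14
Reactants: 22 (5S)-5-{(2E)-4-[(tert-butyldiphenylsilyl)oxy]-3-methylbut-2-en-1-yl}-2,4,4-trimethylcyclohex-2-en-1-one
Product: 23 (1S,5S)-5-{(2E)-4-[(tert-butyldiphenylsilyl)oxy]-3-methylbut-2-en-1-yl}-2,4,4-trimethylcyclohex-2-en-1-ol
Conditions: (R)-Me-CBS oxazaborolidine (0.3 equiv), catecholborane (1.8 equiv), toluene, −78 °C; aq. NaOH work-up
Reagents that add atoms: none
Why: Corey–Bakshi–Shibata reduction with the enantiomeric catalyst should give the 1S carbinol, trans to the C-5 side chain; here the catalyst must override the substrate's own preference, which is plausible because α-methyl cyclic enones are strongly catalyst-controlled substrates.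

Step 15
Reactants: 23 (1S,5S)-5-{(2E)-4-[(tert-butyldiphenylsilyl)oxy]-3-methylbut-2-en-1-yl}-2,4,4-trimethylcyclohex-2-en-1-ol; 12 1-bromobut-2-yne
Product: 24 tert-butyl{[(2E)-4-[(1S,5S)-5-(but-2-yn-1-yloxy)-2,2,4-trimethylcyclohex-3-en-1-yl]-2-methylbut-2-en-1-yl]oxy}diphenylsilane
Conditions: NaH (1.3 equiv), 12 (1.5 equiv), Bu4NI (cat.), THF/DMF, 0 → 25 °C
Reagents that add atoms: 1-bromobut-2-yne (12), CC#CCBr
Why: Williamson etherification as in step 7; the silyl ether is stable to NaH.

Step 16
Reactants: 24 tert-butyl{[(2E)-4-[(1S,5S)-5-(but-2-yn-1-yloxy)-2,2,4-trimethylcyclohex-3-en-1-yl]-2-methylbut-2-en-1-yl]oxy}diphenylsilane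
Product: 26 1-[(1S,5R)-5-{(2E)-4-[(tert-butyldiphenylsilyl)oxy]-3-methylbut-2-en-1-yl}-2,6,6-trimethylcyclohex-2-en-1-yl]but-2-yn-1-ol (mixture of carbinol epimers), via α-lithio ether 25 (not isolated)
Conditions: n-BuLi (1.5 equiv), THF, −78 → −30 °C; then H2O
Reagents that add atoms: none
Why: The same [2,3]-Wittig rearrangement as in step 8 on the trans ether; the C–O bond is pseudo-axial with the C-2' chain equatorial in the favoured half-chair, and suprafacial delivery of C-7' to the oxygen face, opposite to the C-2' chain, gives the 2,6-trans ring (6'S).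

Step 17
Reactants: 26 1-[(1S,5R)-5-{(2E)-4-[(tert-butyldiphenylsilyl)oxy]-3-methylbut-2-en-1-yl}-2,6,6-trimethylcyclohex-2-en-1-yl]but-2-yn-1-ol
Product: 28 (3E)-4-[(1S,5R)-5-{(2E)-4-[(tert-butyldiphenylsilyl)oxy]-3-methylbut-2-en-1-yl}-2,6,6-trimethylcyclohex-2-en-1-yl]but-3-en-2-one, via allenol 27 (not isolated)
Conditions: ReOCl3(OPPh3)(SMe2) (5 mol %), DME, 25 °C
Reagents that add atoms: none
Why: Meyer–Schuster rearrangement as in step 9; the mild oxo-rhenium catalyst is expected to leave the primary allylic silyl ether in place.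

Step 18
Reactants: 28 (3E)-4-[(1S,5R)-5-{(2E)-4-[(tert-butyldiphenylsilyl)oxy]-3-methylbut-2-en-1-yl}-2,6,6-trimethylcyclohex-2-en-1-yl]but-3-en-2-one; 18 vinylmagnesium bromide
Product: 29 (1E)-1-[(1S,5R)-5-{(2E)-4-[(tert-butyldiphenylsilyl)oxy]-3-methylbut-2-en-1-yl}-2,6,6-trimethylcyclohex-2-en-1-yl]-3-methylpenta-1,4-dien-3-ol (mixture of carbinol epimers)
Conditions: 18 (1.5 equiv), THF, −20 → 0 °C; aq. NH4Cl
Reagents that add atoms: vinylmagnesium bromide (18), C=C[Mg]Br
Why: 1,2-addition of the vinyl Grignard reagent as in step 10; the carbinol centre is erased in step 19.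

Step 19
Reactants: 29 (1E)-1-[(1S,5R)-5-{(2E)-4-[(tert-butyldiphenylsilyl)oxy]-3-methylbut-2-en-1-yl}-2,6,6-trimethylcyclohex-2-en-1-yl]-3-methylpenta-1,4-dien-3-ol
Product: 30 [(2E,4E)-5-[(1S,5R)-5-{(2E)-4-[(tert-butyldiphenylsilyl)oxy]-3-methylbut-2-en-1-yl}-2,6,6-trimethylcyclohex-2-en-1-yl]-3-methylpenta-2,4-dien-1-yl]triphenylphosphonium bromide
Conditions: PPh3·HBr (1.05 equiv), CH2Cl2, 0 °C; trituration
Reagents that add atoms: triphenylphosphine hydrobromide, [Br-].c1ccc(cc1)[PH+](c1ccccc1)c1ccccc1
Why: Allylic phosphonium salt formation as in step 11; the tertiary pentadienylic carbinol ionises far faster than the primary allylic silyl ether, and the TBDPS group is the most acid-stable common silyl ether.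

**Assembly (steps 20 to 22)**

Step 20
Reactants: 20 [(2E,4E)-3-methyl-5-[(1R,5S)-2,6,6-trimethyl-5-(3-methylbut-2-en-1-yl)cyclohex-2-en-1-yl]penta-2,4-dien-1-yl]triphenylphosphonium bromide; 31 (2E,4E,6E)-2,7-dimethylocta-2,4,6-trienedial
Product: 33 (2E,4E,6E,8E,10E,12E)-2,7,11-trimethyl-13-[(1R,5S)-2,6,6-trimethyl-5-(3-methylbut-2-en-1-yl)cyclohex-2-en-1-yl]trideca-2,4,6,8,10,12-hexaenal, via ylide 32 (not isolated)
Conditions: 31 (3 equiv), NaOMe (1.1 equiv), CH2Cl2/MeOH, 0 → 25 °C, dark, Ar; then I2 (cat.), hexane, 25 °C (Z → E)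
Reagents that add atoms: (2E,4E,6E)-2,7-dimethylocta-2,4,6-trienedial (31), O=C/C(C)=C/C=C/C=C(C)/C=O
Why: Wittig olefination forming C-11=C-12; the excess of 31 and the lower electrophilicity of the remaining vinylogous aldehyde should ensure mono-olefination; the new double bond forms as an E/Z mixture that iodine equilibrates to E; the ε-ring methine is not acidic enough for methoxide.

Step 21
Reactants: 30 [(2E,4E)-5-[(1S,5R)-5-{(2E)-4-[(tert-butyldiphenylsilyl)oxy]-3-methylbut-2-en-1-yl}-2,6,6-trimethylcyclohex-2-en-1-yl]-3-methylpenta-2,4-dien-1-yl]triphenylphosphonium bromide; 33 (2E,4E,6E,8E,10E,12E)-2,7,11-trimethyl-13-[(1R,5S)-2,6,6-trimethyl-5-(3-methylbut-2-en-1-yl)cyclohex-2-en-1-yl]trideca-2,4,6,8,10,12-hexaenal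
Product: 35 (all-E,2S,6R,2'R,6'S)-2'-{(2E)-4-[(tert-butyldiphenylsilyl)oxy]-3-methylbut-2-en-1-yl}-2-(3-methylbut-2-en-1-yl)-ε,ε-carotene, via ylide 34 (not isolated)
Conditions: NaOMe (1.2 equiv), CH2Cl2/MeOH, 0 → 25 °C, dark, Ar; then heptane, reflux (Z → E)
Reagents that add atoms: none
Why: Wittig olefination forming C-11'=C-12' and completing the nonaene; thermal equilibration in a hydrocarbon solvent should bring the 11'Z isomer to the all-E polyene, as is usual for carotenoids; no stereocentre is touched.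

Step 22
Reactants: 35 (all-E,2S,6R,2'R,6'S)-2'-{(2E)-4-[(tert-butyldiphenylsilyl)oxy]-3-methylbut-2-en-1-yl}-2-(3-methylbut-2-en-1-yl)-ε,ε-carotene
Product: 36 (all-E,2S,6R,2'R,6'S)-2'-[(2E)-4-hydroxy-3-methylbut-2-en-1-yl]-2-(3-methylbut-2-en-1-yl)-ε,ε-carotene (target)
Conditions: Bu4NF (2 equiv), AcOH (2 equiv), THF, 0 → 25 °C, dark, Ar
Reagents that add atoms: none
Why: Fluoride cleavage of the silyl ether, buffered with acetic acid so that neither base nor acid acts on the polyene or the ε-rings; this should release the target.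

## Compound list

1 | 2,4,4-trimethylcyclohex-2-en-1-one | CC1=CC(C)(C)CCC1=O | starting material
2 | 2,4,4-trimethylcyclohexa-2,5-dien-1-one | CC1=CC(C)(C)C=CC1=O | intermediate
3 | potassium trifluoro(vinyl)borate | C=C[B-](F)(F)F.[K+] | starting material
4 | (5R)-5-ethenyl-2,4,4-trimethylcyclohex-2-en-1-one | CC1=CC(C)(C)[C@@H](C=C)CC1=O | intermediate
5 | (5S)-2,4,4-trimethyl-5-[2-(4,4,5,5-tetramethyl-1,3,2-dioxaborolan-2-yl)ethyl]cyclohex-2-en-1-one | CC1=CC(C)(C)[C@@H](CCB2OC(C)(C)C(C)(C)O2)CC1=O | intermediate (not isolated)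
6 | (5S)-5-(2-hydroxyethyl)-2,4,4-trimethylcyclohex-2-en-1-one | CC1=CC(C)(C)[C@@H](CCO)CC1=O | intermediate
7 | 2-[(1S)-2,2,4-trimethyl-5-oxocyclohex-3-en-1-yl]acetaldehyde | CC1=CC(C)(C)[C@@H](CC=O)CC1=O | intermediate
8 | isopropyltriphenylphosphonium iodide | CC(C)[P+](c1ccccc1)(c1ccccc1)c1ccccc1.[I-] | starting material
9 | triphenyl(propan-2-ylidene)-λ5-phosphane | CC(C)=P(c1ccccc1)(c1ccccc1)c1ccccc1 | intermediate (not isolated)
10 | (5S)-2,4,4-trimethyl-5-(3-methylbut-2-en-1-yl)cyclohex-2-en-1-one | CC1=CC(C)(C)[C@@H](CC=C(C)C)CC1=O | intermediate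
11 | (1R,5S)-2,4,4-trimethyl-5-(3-methylbut-2-en-1-yl)cyclohex-2-en-1-ol | CC1=CC(C)(C)[C@@H](CC=C(C)C)C[C@H]1O | intermediate
12 | 1-bromobut-2-yne | CC#CCBr | starting material
13 | (4S,6R)-6-(but-2-yn-1-yloxy)-1,3,3-trimethyl-4-(3-methylbut-2-en-1-yl)cyclohex-1-ene | CC1=CC(C)(C)[C@@H](CC=C(C)C)C[C@H]1OCC#CC | intermediate
14 | (1-{[(1R,5S)-2,4,4-trimethyl-5-(3-methylbut-2-en-1-yl)cyclohex-2-en-1-yl]oxy}but-2-yn-1-yl)lithium | CC1=CC(C)(C)[C@@H](CC=C(C)C)C[C@H]1OC([Li])C#CC | intermediate (not isolated)
15 | 1-[(1R,5S)-2,6,6-trimethyl-5-(3-methylbut-2-en-1-yl)cyclohex-2-en-1-yl]but-2-yn-1-ol (carbinol epimers) | CC(C)=CC[C@H]1CC=C(C)[C@@H](C(O)C#CC)C1(C)C | intermediate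
16 | 4-[(1R,5S)-2,6,6-trimethyl-5-(3-methylbut-2-en-1-yl)cyclohex-2-en-1-yl]buta-2,3-dien-2-ol | CC(C)=CC[C@H]1CC=C(C)[C@@H](C=C=C(C)O)C1(C)C | intermediate (not isolated)
17 | (3E)-4-[(1R,5S)-2,6,6-trimethyl-5-(3-methylbut-2-en-1-yl)cyclohex-2-en-1-yl]but-3-en-2-one | CC(C)=CC[C@H]1CC=C(C)[C@@H](/C=C/C(C)=O)C1(C)C | intermediate
18 | vinylmagnesium bromide | C=C[Mg]Br | starting material
19 | (1E)-3-methyl-1-[(1R,5S)-2,6,6-trimethyl-5-(3-methylbut-2-en-1-yl)cyclohex-2-en-1-yl]penta-1,4-dien-3-ol (carbinol epimers) | CC(C)=CC[C@H]1CC=C(C)[C@@H](/C=C/C(C)(O)C=C)C1(C)C | intermediate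
20 | [(2E,4E)-3-methyl-5-[(1R,5S)-2,6,6-trimethyl-5-(3-methylbut-2-en-1-yl)cyclohex-2-en-1-yl]penta-2,4-dien-1-yl]triphenylphosphonium bromide | CC(C)=CC[C@H]1CC=C(C)[C@@H](/C=C/C(C)=C/C[P+](c2ccccc2)(c2ccccc2)c2ccccc2)C1(C)C.[Br-] | intermediate
21 | (5S)-5-[(2E)-4-hydroxy-3-methylbut-2-en-1-yl]-2,4,4-trimethylcyclohex-2-en-1-one | CC1=CC(C)(C)[C@@H](C/C=C(\C)CO)CC1=O | intermediate
22 | (5S)-5-{(2E)-4-[(tert-butyldiphenylsilyl)oxy]-3-methylbut-2-en-1-yl}-2,4,4-trimethylcyclohex-2-en-1-one | CC1=CC(C)(C)[C@@H](C/C=C(\C)CO[Si](c2ccccc2)(c2ccccc2)C(C)(C)C)CC1=O | intermediate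
23 | (1S,5S)-5-{(2E)-4-[(tert-butyldiphenylsilyl)oxy]-3-methylbut-2-en-1-yl}-2,4,4-trimethylcyclohex-2-en-1-ol | CC1=CC(C)(C)[C@@H](C/C=C(\C)CO[Si](c2ccccc2)(c2ccccc2)C(C)(C)C)C[C@@H]1O | intermediate
24 | tert-butyl{[(2E)-4-[(1S,5S)-5-(but-2-yn-1-yloxy)-2,2,4-trimethylcyclohex-3-en-1-yl]-2-methylbut-2-en-1-yl]oxy}diphenylsilane | CC1=CC(C)(C)[C@@H](C/C=C(\C)CO[Si](c2ccccc2)(c2ccccc2)C(C)(C)C)C[C@@H]1OCC#CC | intermediate
25 | [1-({(1S,5S)-5-[(2E)-4-{[tert-butyl(diphenyl)silyl]oxy}-3-methylbut-2-en-1-yl]-2,4,4-trimethylcyclohex-2-en-1-yl}oxy)but-2-yn-1-yl]lithium | CC1=CC(C)(C)[C@@H](C/C=C(\C)CO[Si](c2ccccc2)(c2ccccc2)C(C)(C)C)C[C@@H]1OC([Li])C#CC | intermediate (not isolated)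
26 | 1-[(1S,5R)-5-{(2E)-4-[(tert-butyldiphenylsilyl)oxy]-3-methylbut-2-en-1-yl}-2,6,6-trimethylcyclohex-2-en-1-yl]but-2-yn-1-ol (carbinol epimers) | CC#CC(O)[C@H]1C(C)=CC[C@H](C/C=C(\C)CO[Si](c2ccccc2)(c2ccccc2)C(C)(C)C)C1(C)C | intermediate
27 | 4-[(1S,5R)-5-{(2E)-4-[(tert-butyldiphenylsilyl)oxy]-3-methylbut-2-en-1-yl}-2,6,6-trimethylcyclohex-2-en-1-yl]buta-2,3-dien-2-ol | CC(O)=C=C[C@H]1C(C)=CC[C@H](C/C=C(\C)CO[Si](c2ccccc2)(c2ccccc2)C(C)(C)C)C1(C)C | intermediate (not isolated)
28 | (3E)-4-[(1S,5R)-5-{(2E)-4-[(tert-butyldiphenylsilyl)oxy]-3-methylbut-2-en-1-yl}-2,6,6-trimethylcyclohex-2-en-1-yl]but-3-en-2-one | CC(=O)/C=C/[C@H]1C(C)=CC[C@H](C/C=C(\C)CO[Si](c2ccccc2)(c2ccccc2)C(C)(C)C)C1(C)C | intermediate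
29 | (1E)-1-[(1S,5R)-5-{(2E)-4-[(tert-butyldiphenylsilyl)oxy]-3-methylbut-2-en-1-yl}-2,6,6-trimethylcyclohex-2-en-1-yl]-3-methylpenta-1,4-dien-3-ol (carbinol epimers) | C=CC(C)(O)/C=C/[C@H]1C(C)=CC[C@H](C/C=C(\C)CO[Si](c2ccccc2)(c2ccccc2)C(C)(C)C)C1(C)C | intermediate
30 | [(2E,4E)-5-[(1S,5R)-5-{(2E)-4-[(tert-butyldiphenylsilyl)oxy]-3-methylbut-2-en-1-yl}-2,6,6-trimethylcyclohex-2-en-1-yl]-3-methylpenta-2,4-dien-1-yl]triphenylphosphonium bromide | c3ccccc3[P+](c3ccccc3)(c3ccccc3)C/C=C(C)/C=C/[C@H]1C(C)=CC[C@H](C/C=C(\C)CO[Si](c2ccccc2)(c2ccccc2)C(C)(C)C)C1(C)C.[Br-] | intermediate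
31 | (2E,4E,6E)-2,7-dimethylocta-2,4,6-trienedial | O=C/C(C)=C/C=C/C=C(C)/C=O | starting material
32 | [(2E,4E)-3-methyl-5-[(1R,5S)-2,6,6-trimethyl-5-(3-methylbut-2-en-1-yl)cyclohex-2-en-1-yl]penta-2,4-dien-1-ylidene]triphenyl-λ5-phosphane | CC(C)=CC[C@H]1CC=C(C)[C@@H](/C=C/C(C)=C/C=P(c2ccccc2)(c2ccccc2)c2ccccc2)C1(C)C | intermediate (not isolated)
33 | (2E,4E,6E,8E,10E,12E)-2,7,11-trimethyl-13-[(1R,5S)-2,6,6-trimethyl-5-(3-methylbut-2-en-1-yl)cyclohex-2-en-1-yl]trideca-2,4,6,8,10,12-hexaenal | CC(C)=CC[C@H]1CC=C(C)[C@@H](/C=C/C(C)=C/C=C/C(C)=C/C=C/C=C(C)/C=O)C1(C)C | intermediate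
34 | [(2E,4E)-5-[(1S,5R)-5-{(2E)-4-[(tert-butyldiphenylsilyl)oxy]-3-methylbut-2-en-1-yl}-2,6,6-trimethylcyclohex-2-en-1-yl]-3-methylpenta-2,4-dien-1-ylidene]triphenyl-λ5-phosphane | c3ccccc3P(c3ccccc3)(c3ccccc3)=C/C=C(C)/C=C/[C@H]1C(C)=CC[C@H](C/C=C(\C)CO[Si](c2ccccc2)(c2ccccc2)C(C)(C)C)C1(C)C | intermediate (not isolated)
35 | (all-E,2S,6R,2'R,6'S)-2'-{(2E)-4-[(tert-butyldiphenylsilyl)oxy]-3-methylbut-2-en-1-yl}-2-(3-methylbut-2-en-1-yl)-ε,ε-carotene | CC(C)=CC[C@H]1CC=C(C)[C@@H](/C=C/C(C)=C/C=C/C(C)=C/C=C/C=C(C)/C=C/C=C(C)/C=C/[C@H]2C(C)=CC[C@H](C/C=C(\C)CO[Si](c3ccccc3)(c3ccccc3)C(C)(C)C)C2(C)C)C1(C)C | intermediate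
36 | (all-E,2S,6R,2'R,6'S)-2'-[(2E)-4-hydroxy-3-methylbut-2-en-1-yl]-2-(3-methylbut-2-en-1-yl)-ε,ε-carotene | CC(C)=CC[C@H]1CC=C(C)[C@@H](/C=C/C(C)=C/C=C/C(C)=C/C=C/C=C(C)/C=C/C=C(C)/C=C/[C@H]2C(C)=CC[C@H](C/C=C(\C)CO)C2(C)C)C1(C)C | target

## Step count and risk

Total step count: 22. Longest linear sequence: 15 steps (1 to 5, 12 to 19, 21, 22).

Least certain steps:

**Step 8 (key step).**
- What may go wrong: lithiation at the terminal methyl or at C-4–H instead of O–CH2; and leakage into the [1,2]-shift through a radical pair if the concerted path is slowed, because in the cis series the pseudo-axial C–O bond forces the C-2 chain axial as well. Step 16 is the same reaction on the trans ether, the conformationally easier case.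
- Fallback: it sets out from 11 and returns at 17. The alkoxide of 11 (KH, THF) is alkylated with Bu3SnCH2I to the stannylmethyl ether F1. Tin–lithium exchange with n-BuLi at −78 °C generates the α-alkoxy carbanion with no choice of site, and its Wittig–Still [2,3] shift gives the homoallylic alcohol F2 with the same transfer of chirality. Buffered Dess–Martin oxidation gives the aldehyde F3. Horner–Wadsworth–Emmons olefination with diethyl (2-oxopropyl)phosphonate and Ba(OH)2 in wet THF forms C-7=C-8 and gives 17. This changes the migrating unit to one carbon and builds C-8 to C-10 by olefination, at the price of handling an epimerisable β,γ-unsaturated aldehyde.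

**Step 2.**
- What may go wrong: slow insertion at the β-carbon next to the quaternary centre, protodeboronation of 3 outrunning addition, or eroded facial selectivity.
- Fallback: it sets out from 2 and returns at 10. A copper-catalysed asymmetric conjugate addition of di(but-3-enyl)zinc (Cu(OTf)2 with a binaphthol-derived phosphoramidite ligand of the appropriate hand, toluene, −25 °C), a reaction type established on 4,4-dialkylcyclohexadienones, gives the butenyl enone F4. One-position alkene isomerisation with [CpRu(NCMe)(2-(i-Pr2P)-4-t-Bu-1-methylimidazole)]PF6 in acetone gives the (E)-but-2-enyl enone F5. Cross-metathesis with excess 2-methylbut-2-ene and the second-generation Grubbs catalyst RuCl2(=CHPh)(H2IMes)(PCy3) gives 10, bypassing 4 to 7.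

**Step 14.**
- What may go wrong: poor facial selectivity, because the catalyst works against the substrate's own bias and the cis carbinol may dominate.
- Fallback: it sets out from 22 and returns at 23. Reduction with the (S)-catalyst, in concert with the substrate, gives the cis alcohol F6. Mitsunobu reaction (4-nitrobenzoic acid, PPh3, DIAD, THF) inverts the carbinol to the trans 4-nitrobenzoate F7. K2CO3 in MeOH gives 23.

**Step 9 (and its twin, step 17).**
- What may go wrong: acid-type side reactions of the oxo-rhenium catalyst, namely migration of the ring alkene, cyclisation of the prenyl group onto a cation, or 1,3-transposition of the allylic silyl ether in series B; and incomplete E selectivity.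
- Fallback: it sets out from 15 and returns at 17. Acetylation (Ac2O, DMAP, Et3N) gives the propargylic acetate F8. A [3,3] acyloxy shift catalysed by AgBF4 in CH2Cl2 gives the allenyl acetate F9. Methanolysis with K2CO3 in MeOH releases the enolate, which protonates to the E-enone 17.

**Step 12.**
- What may go wrong: over-oxidation to the enal, incomplete conversion, or attack at the position α to the ketone.
- Fallback: it sets out from 7 and returns at 23. Wittig reaction of 7 with ethyl 2-(triphenylphosphoranylidene)propanoate in CH2Cl2 gives the E-enoate F10. Reduction with the (R)-Me-CBS catalyst and catecholborane gives the trans hydroxy ester F11. Reduction with i-Bu2AlH at −78 °C gives the diol F12. Selective silylation of the primary hydroxyl (TBDPSCl 1.05 equiv, imidazole, −20 °C) gives 23, bypassing 21 and 22.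

## Further compounds

F1 | step 8 | tributyl({[(1R,5S)-2,4,4-trimethyl-5-(3-methylbut-2-en-1-yl)cyclohex-2-en-1-yl]oxy}methyl)stannane | CC1=CC(C)(C)[C@@H](CC=C(C)C)C[C@H]1OC[Sn](CCCC)(CCCC)CCCC
F2 | step 8 | [(1R,5S)-2,6,6-trimethyl-5-(3-methylbut-2-en-1-yl)cyclohex-2-en-1-yl]methanol | CC(C)=CC[C@H]1CC=C(C)[C@@H](CO)C1(C)C
F3 | step 8 | (1R,5S)-2,6,6-trimethyl-5-(3-methylbut-2-en-1-yl)cyclohex-2-ene-1-carbaldehyde | CC(C)=CC[C@H]1CC=C(C)[C@@H](C=O)C1(C)C
F4 | step 2 | (5S)-5-(but-3-en-1-yl)-2,4,4-trimethylcyclohex-2-en-1-one | CC1=CC(C)(C)[C@@H](CCC=C)CC1=O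
F5 | step 2 | (5S)-5-[(2E)-but-2-en-1-yl]-2,4,4-trimethylcyclohex-2-en-1-one | CC1=CC(C)(C)[C@@H](C/C=C/C)CC1=O
F6 | step 14 | (1R,5S)-5-{(2E)-4-[(tert-butyldiphenylsilyl)oxy]-3-methylbut-2-en-1-yl}-2,4,4-trimethylcyclohex-2-en-1-ol | CC1=CC(C)(C)[C@@H](C/C=C(\C)CO[Si](c2ccccc2)(c2ccccc2)C(C)(C)C)C[C@H]1O
F7 | step 14 | (1S,5S)-5-{(2E)-4-[(tert-butyldiphenylsilyl)oxy]-3-methylbut-2-en-1-yl}-2,4,4-trimethylcyclohex-2-en-1-yl 4-nitrobenzoate | CC1=CC(C)(C)[C@@H](C/C=C(\C)CO[Si](c2ccccc2)(c2ccccc2)C(C)(C)C)C[C@@H]1OC(=O)c3ccc(cc3)[N+](=O)[O-]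
F8 | step 9 | 1-[(1R,5S)-2,6,6-trimethyl-5-(3-methylbut-2-en-1-yl)cyclohex-2-en-1-yl]but-2-yn-1-yl acetate | CC(C)=CC[C@H]1CC=C(C)[C@@H](C(OC(C)=O)C#CC)C1(C)C
F9 | step 9 | 4-[(1R,5S)-2,6,6-trimethyl-5-(3-methylbut-2-en-1-yl)cyclohex-2-en-1-yl]buta-2,3-dien-2-yl acetate | CC(C)=CC[C@H]1CC=C(C)[C@@H](C=C=C(C)OC(C)=O)C1(C)C
F10 | step 12 | ethyl (2E)-2-methyl-4-[(1S)-2,2,4-trimethyl-5-oxocyclohex-3-en-1-yl]but-2-enoate | CC1=CC(C)(C)[C@@H](C/C=C(\C)C(=O)OCC)CC1=O
F11 | step 12 | ethyl (2E)-4-[(1S,5S)-5-hydroxy-2,2,4-trimethylcyclohex-3-en-1-yl]-2-methylbut-2-enoate | CC1=CC(C)(C)[C@@H](C/C=C(\C)C(=O)OCC)C[C@@H]1O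
F12 | step 12 | (1S,5S)-5-[(2E)-4-hydroxy-3-methylbut-2-en-1-yl]-2,4,4-trimethylcyclohex-2-en-1-ol | CC1=CC(C)(C)[C@@H](C/C=C(\C)CO)C[C@@H]1O
A1 | alternative 1 | (3E,5E,9R)-6,10-dimethyl-9-(3-methylbut-2-en-1-yl)undeca-3,5,10-trien-2-one | CC(=O)/C=C/C=C(C)/CC[C@H](CC=C(C)C)C(C)=C
A2 | alternative 2 | (3R,5S)-3-ethenyl-2,4,4-trimethyl-5-(3-methylbut-2-en-1-yl)cyclohex-1-en-1-yl trifluoromethanesulfonate | CC(C)=CC[C@H]1CC(OS(=O)(=O)C(F)(F)F)=C(C)[C@H](C=C)C1(C)C
A3 | alternative 3 | (1R,5R)-4,6,6-trimethylbicyclo[3.1.1]hept-3-en-2-one (verbenone) | CC1=CC(=O)[C@@H]2C[C@H]1C2(C)C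
A4 | alternative 3 | (4R,6R)-3,4,5,5-tetramethyl-6-(3-methylbut-2-en-1-yl)cyclohex-2-en-1-one | CC1=CC(=O)[C@H](CC=C(C)C)C(C)(C)[C@@H]1C
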